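**Plan**
- Retrosynthesis: the three MOM ethers are removed first. Then O1–C8a and C4–C4a of ring C are cut together, giving a ring A aryne (C4a≡C8a) and an (S)-3-aryl-3-oxypropanoate that carries ring B, C2 and C3. Last come the C8–CH2 bond (Negishi) and the α-alkylation that builds the lavandulyl unit.
- Enabling feature: ring A is a phloroglucinol whose C5 oxygen sits on the carbon next to C4a. In the C4a≡C8a aryne this oxygen steers an oxygen nucleophile to C8a and leaves the carbanion on C4a, at six-ring distance from the ester carbonyl of the chain just attached.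
- Forward: ring A is dressed by two directed ortho-metalations (SiMe3 at C4a; iodide, then lavandulyl, at C8) and turned into the ortho-silylaryl triflate. Ring B arrives as a silylated β-hydroxy ester. Ring C is closed last onto the intact ring A, then the MOM groups are removed.
- Stereochemistry: the side-chain centre comes from an Evans deconjugative alkylation ((S)-4-benzyloxazolidinone). C2 comes from (R)-BINAP–ruthenium hydrogenation of a β-keto ester and is carried through the annulation with its C–O bond never broken.

Key step: step 16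

Remark: the side-chain stereocentre is (R) in the target, but the same spatial arrangement is (S) in lavandulol and in its acyl, iodide and zinc derivatives, because the CH2X arm changes CIP rank.

Step 1
Reactants: 1 (S)-4-benzyloxazolidin-2-one; 2 3-methylbut-2-enoyl chloride
Product: 4 (S)-4-benzyl-3-(3-methylbut-2-enoyl)oxazolidin-2-one, via lithium salt 3 (not isolated)
Conditions: n-BuLi, THF, −78 °C; then 2, −78 → 0 °C
Reagents that add atoms: none
Why: N-acylation of the lithiated oxazolidinone with an acid chloride is the standard loading of an Evans auxiliary and should leave the conjugated alkene untouched.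

Step 2
Reactants: 4 (S)-4-benzyl-3-(3-methylbut-2-enoyl)oxazolidin-2-one; 5 1-bromo-3-methylbut-2-ene (prenyl bromide)
Product: 7 (S)-4-benzyl-3-[(2S)-5-methyl-2-(prop-1-en-2-yl)hex-4-enoyl]oxazolidin-2-one, via sodium dienolate 6 (not isolated)
Conditions: NaN(SiMe3)2, THF, −78 °C; then 5, −78 → −40 °C
Reagents that add atoms: none
Why: γ-deprotonation should give the chelated (Z)-dienolate, which is expected to alkylate at the α-carbon on the face away from the benzyl group (Evans deconjugative alkylation), setting the side-chain stereocentre and leaving the isopropenyl group out of conjugation.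

Step 3
Reactants: 7 (S)-4-benzyl-3-[(2S)-5-methyl-2-(prop-1-en-2-yl)hex-4-enoyl]oxazolidin-2-one
Product: 8 (S)-lavandulol [(2S)-5-methyl-2-(prop-1-en-2-yl)hex-4-en-1-ol]
Conditions: LiBH4, MeOH (1 equiv), Et2O, 0 °C
Reagents that add atoms: none
Why: reductive cleavage of the N-acyl oxazolidinone with LiBH4 should give the primary alcohol and the recoverable auxiliary under non-basic conditions, so the α-centre next to the isopropenyl group is neither epimerised nor drawn into conjugation.

Step 4
Reactants: 8 (S)-lavandulol
Product: 9 (S)-lavandulyl iodide [(3S)-3-(iodomethyl)-2,6-dimethylhepta-1,5-diene]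
Conditions: I2, PPh3, imidazole, CH2Cl2, 0 °C → rt
Reagents that add atoms: iodine, II
Why: Appel-type iodination is an SN2 displacement at the primary carbon, so the adjacent stereocentre and both alkenes should stay intact.

Step 5
Reactants: 10 5-methoxyresorcinol (5-methoxybenzene-1,3-diol)
Product: 11 3-methoxy-5-(methoxymethoxy)phenol
Conditions: MOMCl (0.9 equiv), i-Pr2NEt, CH2Cl2, 0 °C → rt; diol in excess, diol and bis-ether recycled
Reagents that add atoms: chloromethyl methyl ether, COCCl
Why: O-alkylation of one of two equivalent phenols (statistical monoprotection of a symmetric diphenol) differentiates the future C5 oxygen (MOM) from the future C8a oxygen (free).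

Step 6
Reactants: 11 3-methoxy-5-(methoxymethoxy)phenol
Product: 12 3-methoxy-5-(methoxymethoxy)phenyl N,N-diethylcarbamate
Conditions: Et2NCOCl, K2CO3, MeCN, reflux
Reagents that add atoms: N,N-diethylcarbamoyl chloride, CCN(CC)C(=O)Cl
Why: O-carbamoylation puts the strongest oxygen-based directing group for ortho-metalation on the future C8a oxygen.

Step 7
Reactants: 12 3-methoxy-5-(methoxymethoxy)phenyl N,N-diethylcarbamate
Product: 14 5-methoxy-3-(methoxymethoxy)-2-(trimethylsilyl)phenyl N,N-diethylcarbamate, via aryllithium 13 (not isolated)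
Conditions: s-BuLi, TMEDA, THF, −78 °C; then Me3SiCl, −78 °C → rt
Reagents that add atoms: chlorotrimethylsilane, C[Si](C)(C)Cl
Why: directed ortho-metalation should take place at the carbon flanked by the carbamate and the MOM ether (cooperative effect of the two strongest directors, the future C4a), and at −78 °C the aryllithium is silylated before an anionic ortho-Fries shift can start.

Step 8
Reactants: 14 5-methoxy-3-(methoxymethoxy)-2-(trimethylsilyl)phenyl N,N-diethylcarbamate
Product: 16 2-iodo-3-methoxy-5-(methoxymethoxy)-6-(trimethylsilyl)phenyl N,N-diethylcarbamate, via aryllithium 15 (not isolated)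
Conditions: s-BuLi, TMEDA, THF, −78 °C; then I2, THF, −78 °C
Reagents that add atoms: iodine, II
Why: the second directed ortho-metalation should go to the only position left ortho to the carbamate (future C8, also flanked by the methoxy group), the carbamate outranking the MOM ether as director and being turned towards this side by the neighbouring silyl group, and the cold iodine quench pre-empts the ortho-Fries shift.

Step 9
Reactants: 9 (S)-lavandulyl iodide; 16 2-iodo-3-methoxy-5-(methoxymethoxy)-6-(trimethylsilyl)phenyl N,N-diethylcarbamate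
Product: 18 3-methoxy-5-(methoxymethoxy)-2-[(2R)-5-methyl-2-(prop-1-en-2-yl)hex-4-en-1-yl]-6-(trimethylsilyl)phenyl N,N-diethylcarbamate, via lavandulylzinc iodide 17 (not isolated)
Conditions: 9, Zn dust (activated with 1,2-dibromoethane and Me3SiCl), LiCl, THF, 40 °C; then 16, Pd(OAc)2 (3 mol%), SPhos (6 mol%), THF, 50 °C
Reagents that add atoms: none
Why: Negishi coupling of a primary alkylzinc iodide with a di-ortho-substituted electron-rich aryl iodide is well served by a bulky biarylphosphine that speeds reductive elimination over β-hydride elimination, and the stereocentre β to zinc is not involved.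

Step 10
Reactants: 18 the lavandulyl aryl carbamate
Product: 19 3-methoxy-5-(methoxymethoxy)-2-[(2R)-5-methyl-2-(prop-1-en-2-yl)hex-4-en-1-yl]-6-(trimethylsilyl)phenol
Conditions: LiAlH4, THF, 0 °C → reflux; aq. potassium sodium tartrate work-up
Reagents that add atoms: none
Why: reductive cleavage of a hindered aryl carbamate by hydride attack at the carbonyl should free the phenoxide while alkenes, MOM ether and aryl silane are inert to LiAlH4.

Step 11
Reactants: 19 the ortho-silyl phenol
Product: 20 3-methoxy-5-(methoxymethoxy)-2-[(2R)-5-methyl-2-(prop-1-en-2-yl)hex-4-en-1-yl]-6-(trimethylsilyl)phenyl trifluoromethanesulfonate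
Conditions: Tf2O, pyridine, CH2Cl2, −20 → 0 °C
Reagents that add atoms: trifluoromethanesulfonic anhydride, O=S(=O)(OS(=O)(=O)C(F)(F)F)C(F)(F)F
Why: O-sulfonylation of the phenol gives the ortho-silylaryl triflate, the standard fluoride-triggered aryne precursor, with pyridine buffering the acid away from alkenes and acetal.

Step 12
Reactants: 21 1-(2,6-dihydroxyphenyl)ethanone
Product: 22 1-[2,6-bis(methoxymethoxy)phenyl]ethanone
Conditions: NaH, MOMCl, DMF, 0 °C → rt
Reagents that add atoms: chloromethyl methyl ether, COCCl
Why: Williamson-type O-alkylation of both hydrogen-bonded phenols as their sodium salts protects ring B in a form stable to base, fluoride and hydrogenation.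

Step 13
Reactants: 22 1-[2,6-bis(methoxymethoxy)phenyl]ethanone
Product: 23 ethyl 3-[2,6-bis(methoxymethoxy)phenyl]-3-oxopropanoate
Conditions: NaH, (EtO)2CO, toluene, 90 °C; then AcOH, 0 °C
Reagents that add atoms: diethyl carbonate, CCOC(=O)OCC
Why: crossed Claisen condensation of the methyl ketone enolate with non-enolisable diethyl carbonate is driven to completion by deprotonation of the β-keto ester formed.

Step 14
Reactants: 23 ethyl 3-[2,6-bis(methoxymethoxy)phenyl]-3-oxopropanoate
Product: 24 ethyl (3S)-3-[2,6-bis(methoxymethoxy)phenyl]-3-hydroxypropanoate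
Conditions: H2 (30 bar), [RuCl(p-cymene)((R)-BINAP)]Cl (1 mol%), EtOH, 50 °C
Reagents that add atoms: none
Why: in the Noyori asymmetric hydrogenation the β-keto ester chelates ruthenium through both carbonyls and hydride reaches the ketone face set by (R)-BINAP, the sense that gives (R)-3-hydroxybutanoates and that reads (S) here because the aryl group outranks the CH2CO2Et arm.

Step 15
Reactants: 24 ethyl (3S)-3-[2,6-bis(methoxymethoxy)phenyl]-3-hydroxypropanoate
Product: 25 ethyl (3S)-3-[2,6-bis(methoxymethoxy)phenyl]-3-(trimethylsilyloxy)propanoate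
Conditions: Me3SiCl, imidazole, CH2Cl2, 0 °C
Reagents that add atoms: chlorotrimethylsilane, C[Si](C)(C)Cl
Why: O-silylation masks the carbinol as a latent alkoxide that fluoride can release under strictly aprotic conditions.

Step 16
Reactants: 20 the ortho-silylaryl triflate; 25 ethyl (3S)-3-[2,6-bis(methoxymethoxy)phenyl]-3-(trimethylsilyloxy)propanoate (2 equiv)
Product: 29 (2S)-2-[2,6-bis(methoxymethoxy)phenyl]-7-methoxy-5-(methoxymethoxy)-8-[(2R)-5-methyl-2-(prop-1-en-2-yl)hex-4-en-1-yl]chroman-4-one, via cesium alkoxide 26 (not isolated), via aryne 27 (not isolated), via aryl cesium adduct 28 (not isolated)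
Conditions: CsF (3 equiv), 18-crown-6, THF (0.3 M in 25), −20 °C → rt; pH 7 phosphate buffer quench
Reagents that add atoms: none
Why: Proposed new method: fluoride strips the silyl group from 25 to give the naked alkoxide 26 and triggers 1,2-elimination of silyl and triflate from 20 to the aryne 27; 26 adds to C8a, the C4a carbanion 28 attacks the ester carbonyl and ethoxide leaves, so the aryne is formally inserted between the oxygen and the acyl carbon of the hydroxy ester. The closest known reaction type is the fluoride-mediated annulation of ortho-silylaryl triflates with salicylate esters to xanthones (phenoxide addition, then aryl-anion acylation), extended here to an aliphatic secondary alkoxide delivered from its silyl ether. Ring C closes by 6-exo-trig acyl substitution after the intermolecular O-arylation. No stereocentre is formed: C2 comes from 25 with its C–O bond untouched, and it should be shielded from retro-oxa-Michael scrambling because the ethoxide released takes the silyl group of the next molecule of 25, so no strong base builds up. The step needs O-attack at C8a and not C4a, which the inductively withdrawing C5 methoxymethoxy group next to C4a secures by distorting the aryne (attack meta to oxygen, carbanion ortho to it). It also needs bimolecular capture to outrun an intramolecular ene reaction of the aryne with the side-chain alkenes and proton quench of 28, for which 25 is used in excess, concentrated and in an aprotic medium.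

Step 17
Reactants: 29 the tris-MOM flavanone
Product: 30 Exiguaflavanone B
Conditions: aq. HCl (3 M), MeOH/THF, rt → 40 °C
Reagents that add atoms: none
Why: acid-catalysed acetal methanolysis should remove the three aryl MOM ethers (the peri one fastest) under conditions that the isolated alkenes, which have no free ortho-phenol to cyclise onto, and the C2 centre are expected to tolerate.

**Compound list**
1 | (S)-4-benzyloxazolidin-2-one | O=C1N[C@@H](Cc2ccccc2)CO1 | starting material
2 | 3-methylbut-2-enoyl chloride | CC(C)=CC(=O)Cl | starting material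
3 | N-lithio-(S)-4-benzyloxazolidin-2-one | [Li]N1[C@@H](Cc2ccccc2)COC1=O | intermediate
4 | (S)-4-benzyl-3-(3-methylbut-2-enoyl)oxazolidin-2-one | CC(C)=CC(=O)N1[C@@H](Cc2ccccc2)COC1=O | intermediate
5 | 1-bromo-3-methylbut-2-ene (prenyl bromide) | CC(C)=CCBr | starting material
6 | sodium (Z)-dienolate of 4 | C=C(C)/C=C(\[O-])N1[C@@H](Cc2ccccc2)COC1=O.[Na+] | intermediate
7 | (S)-4-benzyl-3-[(2S)-5-methyl-2-(prop-1-en-2-yl)hex-4-enoyl]oxazolidin-2-one | C=C(C)[C@H](CC=C(C)C)C(=O)N1[C@@H](Cc2ccccc2)COC1=O | intermediate
8 | (S)-lavandulol, (2S)-5-methyl-2-(prop-1-en-2-yl)hex-4-en-1-ol | C=C(C)[C@H](CC=C(C)C)CO | intermediate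
9 | (S)-lavandulyl iodide, (3S)-3-(iodomethyl)-2,6-dimethylhepta-1,5-diene | C=C(C)[C@H](CC=C(C)C)CI | intermediate
10 | 5-methoxyresorcinol | COc1cc(O)cc(O)c1 | starting material
11 | 3-methoxy-5-(methoxymethoxy)phenol | COCOc1cc(O)cc(OC)c1 | intermediate
12 | 3-methoxy-5-(methoxymethoxy)phenyl N,N-diethylcarbamate | CCN(CC)C(=O)Oc1cc(OC)cc(OCOC)c1 | intermediate
13 | 2-lithio derivative of 12 (lithium between carbamate and MOM ether) | CCN(CC)C(=O)Oc1cc(OC)cc(OCOC)c1[Li] | intermediate
14 | 5-methoxy-3-(methoxymethoxy)-2-(trimethylsilyl)phenyl N,N-diethylcarbamate | CCN(CC)C(=O)Oc1cc(OC)cc(OCOC)c1[Si](C)(C)C | intermediate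
15 | 6-lithio derivative of 14 (lithium between carbamate and methoxy group) | CCN(CC)C(=O)Oc1c([Li])c(OC)cc(OCOC)c1[Si](C)(C)C | intermediate
16 | 2-iodo-3-methoxy-5-(methoxymethoxy)-6-(trimethylsilyl)phenyl N,N-diethylcarbamate | CCN(CC)C(=O)Oc1c(I)c(OC)cc(OCOC)c1[Si](C)(C)C | intermediate
17 | (S)-lavandulylzinc iodide | C=C(C)[C@H](CC=C(C)C)C[Zn]I | intermediate
18 | 3-methoxy-5-(methoxymethoxy)-2-[(2R)-5-methyl-2-(prop-1-en-2-yl)hex-4-en-1-yl]-6-(trimethylsilyl)phenyl N,N-diethylcarbamate | C=C(C)[C@H](CC=C(C)C)Cc1c(OC)cc(OCOC)c([Si](C)(C)C)c1OC(=O)N(CC)CC | intermediate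
19 | 3-methoxy-5-(methoxymethoxy)-2-[(2R)-5-methyl-2-(prop-1-en-2-yl)hex-4-en-1-yl]-6-(trimethylsilyl)phenol | C=C(C)[C@H](CC=C(C)C)Cc1c(OC)cc(OCOC)c([Si](C)(C)C)c1O | intermediate
20 | 3-methoxy-5-(methoxymethoxy)-2-[(2R)-5-methyl-2-(prop-1-en-2-yl)hex-4-en-1-yl]-6-(trimethylsilyl)phenyl trifluoromethanesulfonate | C=C(C)[C@H](CC=C(C)C)Cc1c(OC)cc(OCOC)c([Si](C)(C)C)c1OS(=O)(=O)C(F)(F)F | intermediate
21 | 1-(2,6-dihydroxyphenyl)ethanone | CC(=O)c1c(O)cccc1O | starting material
22 | 1-[2,6-bis(methoxymethoxy)phenyl]ethanone | CC(=O)c1c(OCOC)cccc1OCOC | intermediate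
23 | ethyl 3-[2,6-bis(methoxymethoxy)phenyl]-3-oxopropanoate | CCOC(=O)CC(=O)c1c(OCOC)cccc1OCOC | intermediate
24 | ethyl (3S)-3-[2,6-bis(methoxymethoxy)phenyl]-3-hydroxypropanoate | CCOC(=O)C[C@H](O)c1c(OCOC)cccc1OCOC | intermediate
25 | ethyl (3S)-3-[2,6-bis(methoxymethoxy)phenyl]-3-(trimethylsilyloxy)propanoate | CCOC(=O)C[C@H](O[Si](C)(C)C)c1c(OCOC)cccc1OCOC | intermediate
26 | cesium alkoxide of 24 | CCOC(=O)C[C@H]([O-])c1c(OCOC)cccc1OCOC.[Cs+] | intermediate
27 | aryne: 4-methoxy-6-(methoxymethoxy)-3-[(2R)-5-methyl-2-(prop-1-en-2-yl)hex-4-en-1-yl]benzyne | C=C(C)[C@H](CC=C(C)C)CC1=C(OC)C=C(OCOC)C#C1 | intermediate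
28 | aryl cesium adduct: ethyl (3S)-3-aryloxy-3-[2,6-bis(methoxymethoxy)phenyl]propanoate with cesium on C4a | C=C(C)[C@H](CC=C(C)C)Cc1c(OC)cc(OCOC)c([Cs])c1O[C@H](c1c(OCOC)cccc1OCOC)CC(=O)OCC | intermediate
29 | (2S)-2-[2,6-bis(methoxymethoxy)phenyl]-7-methoxy-5-(methoxymethoxy)-8-[(2R)-5-methyl-2-(prop-1-en-2-yl)hex-4-en-1-yl]chroman-4-one | C=C(C)[C@H](CC=C(C)C)Cc1c(OC)cc(OCOC)c2c1O[C@H](c1c(OCOC)cccc1OCOC)CC2=O | intermediate
30 | Exiguaflavanone B | C=C(C)[C@H](CC=C(C)C)Cc1c(OC)cc(O)c2c1O[C@H](c1c(O)cccc1O)CC2=O | target

**Count and risks**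
Total step count: 17. Longest linear sequence: 9 steps (steps 5–11, 16, 17 from 10; equally steps 1–4, 9–11, 16, 17 from 1).

Steps most likely to fail:

1. Step 16. The aryne may be captured by the side-chain alkenes in an intramolecular ene reaction, the aryl anion may be protonated before ring closure, or the naked alkoxide may undergo retro-aldol cleavage or β-elimination. The fallback avoids the aryne and uses known reactions only. It sets out from 19 and returns at 29. Protodesilylation of 19 (TBAF, THF) gives 3-methoxy-5-(methoxymethoxy)-2-[(2R)-lavandulyl]phenol F1. Mitsunobu etherification (PPh3, DIAD, toluene, 0 °C) of F1 with ethyl (3R)-3-[2,6-bis(methoxymethoxy)phenyl]-3-hydroxypropanoate F2, made from 23 as in step 14 but with the (S)-BINAP catalyst, should give with inversion the (3S)-aryl ether ester F3. Saponification (LiOH, THF/H2O, 0 °C) gives the acid F4. Cyclodehydration of F4 (intramolecular Friedel–Crafts acylation, TFAA, CH2Cl2, 0 °C) at C4a, the only free position ortho to the ether oxygen, gives 29.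

2. Step 14. The two ortho substituents twist the aryl ketone and may cause slow turnover or poor facial selectivity, and the medium may cost MOM groups. The fallback replaces asymmetric catalysis by resolution. It sets out from 23 and returns at 24. NaBH4 (EtOH, −20 °C) gives the racemic hydroxy ester F5. Lipase-catalysed acylation (Burkholderia cepacia lipase, vinyl acetate, MTBE) is expected to convert the (R)-enantiomer into the acetate F6 and leave 24; if the enzyme rejects the hindered carbinol, F5 is separated on a chiral stationary phase.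

3. Step 17. Acid may ionise the benzylic C2–O1 bond (ring opening to the chalcone and unselective reclosure, hence epimerisation at C2) or protonate the side-chain alkenes. The fallback exchanges the acetals for silyl ethers without Brønsted acid. It sets out from 29 and returns at 30. TMSOTf with 2,2'-bipyridyl (CH2Cl2, 0 °C) should convert the three aryl MOM ethers into the tris(trimethylsilyl) ether F7, which is hydrolysed at neutral pH (THF/H2O, rt) to 30.

Further compounds
F1 | step 16 | 3-methoxy-5-(methoxymethoxy)-2-[(2R)-5-methyl-2-(prop-1-en-2-yl)hex-4-en-1-yl]phenol | C=C(C)[C@H](CC=C(C)C)Cc1c(OC)cc(OCOC)cc1O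
F2 | step 16 | ethyl (3R)-3-[2,6-bis(methoxymethoxy)phenyl]-3-hydroxypropanoate | CCOC(=O)C[C@@H](O)c1c(OCOC)cccc1OCOC
F3 | step 16 | ethyl (3S)-3-[2,6-bis(methoxymethoxy)phenyl]-3-{3-methoxy-5-(methoxymethoxy)-2-[(2R)-5-methyl-2-(prop-1-en-2-yl)hex-4-en-1-yl]phenoxy}propanoate | C=C(C)[C@H](CC=C(C)C)Cc1c(OC)cc(OCOC)cc1O[C@H](c1c(OCOC)cccc1OCOC)CC(=O)OCC
F4 | step 16 | (3S)-3-[2,6-bis(methoxymethoxy)phenyl]-3-{3-methoxy-5-(methoxymethoxy)-2-[(2R)-5-methyl-2-(prop-1-en-2-yl)hex-4-en-1-yl]phenoxy}propanoic acid | C=C(C)[C@H](CC=C(C)C)Cc1c(OC)cc(OCOC)cc1O[C@H](c1c(OCOC)cccc1OCOC)CC(=O)O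
F5 | step 14 | racemic ethyl 3-[2,6-bis(methoxymethoxy)phenyl]-3-hydroxypropanoate | CCOC(=O)CC(O)c1c(OCOC)cccc1OCOC
F6 | step 14 | ethyl (3R)-3-acetoxy-3-[2,6-bis(methoxymethoxy)phenyl]propanoate | CCOC(=O)C[C@@H](OC(C)=O)c1c(OCOC)cccc1OCOC
F7 | step 17 | (2S)-2-[2,6-bis(trimethylsilyloxy)phenyl]-7-methoxy-8-[(2R)-5-methyl-2-(prop-1-en-2-yl)hex-4-en-1-yl]-5-(trimethylsilyloxy)chroman-4-one | C=C(C)[C@H](CC=C(C)C)Cc1c(OC)cc(O[Si](C)(C)C)c2c1O[C@H](c1c(O[Si](C)(C)C)cccc1O[Si](C)(C)C)CC2=O
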